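**Plan**

1. Locants: iridoid numbering in the lactone half (C1 lactone carbonyl, C4 with exocyclic C11, C5/C9 ring fusion, C7 and C8 carbinols, C10 the CH2O carbon); guaiane numbering in the acid half (C14 carboxyl). Cuts: C8–C10 (union); lactone half C1–C9, C4–C5 and C7–O; acid half C10–C14, the two bonds to C9 (one-carbon insertion), C3=C4, C1–C2 and C4–C5.
2. Lactone half, forward: cyclopentenone → 3-alkenylcyclopentanone → six-membered lactone ring closed onto the five-membered ring (β-keto lactone) → C7 oxidation to the 7,8-dione enol, O8 as PMB ether → conjugate reduction to the C7 silyl enol ether.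
3. Acid half, forward: 5-isopropylcyclohexenone → cyclopentene ring by metathesis (cis-hydrindanone) → six- to seven-membered ring expansion → dienyl triflate → acid → iodomethyl ester; then union, C7 reduction, PMB removal.
4. Enabling feature: C8 is the fully substituted carbinol carbon of the cyclopentane ring, between carbinol C7 and ring-fusion carbon C9 of the cis-fused cyclopenta[c]pyranone. With C7 as a ketone, C8 is an enolate carbon whose convex face (anti to the C9–C1 bond) is the face that carries C10 in the target; C10, bonded to the ester oxygen, is electrophilic as its iodide, so it can enter last with the whole guaiane acid attached.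
5. Stereochemistry: C5 from Rh/(R)-BINAP conjugate addition; C9, C8 and C7 in turn from convex-face delivery of hydride, of C10 and of hydride. In the acid half an organocatalytically set isopropyl stereocenter directs C5 (trans conjugate addition), C1 (cis fusion by equilibration) and C4 (convex-face hydrogenation) and is then erased in the diene.
6. Helpers: C7 ketone, O8 PMB ether, O7 silyl group and the iodide; all are removed in steps 22 to 24.

Key step: step 22

Remark: the (R)-configured catalysts in steps 3 and 11 are assigned from the usual facial models of these catalyst classes; if a model fails for these substrates, the mirror-image catalyst is used.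

Step 1
Reactants: 1 2-bromoprop-2-en-1-ol
Product: 2 tert-butyl[(2-bromoprop-2-en-1-yl)oxy]dimethylsilane
Conditions: t-BuMe2SiCl, imidazole, CH2Cl2, 0 °C to rt
Reagents that add atoms: tert-butyldimethylsilyl chloride CC(C)(C)[Si](C)(C)Cl
Why: Silyl ether formation protects the primary allylic hydroxyl for the two metal-catalysed steps that follow.

Step 2
Reactants: 2 tert-butyl[(2-bromoprop-2-en-1-yl)oxy]dimethylsilane
Product: 3 tert-butyldimethyl{[2-(4,4,5,5-tetramethyl-1,3,2-dioxaborolan-2-yl)prop-2-en-1-yl]oxy}silane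
Conditions: B2pin2, PdCl2(PPh3)2 (3 mol%), PPh3, KOPh, toluene, 50 °C
Reagents that add atoms: bis(pinacolato)diboron CC1(C)OB(OC1(C)C)B1OC(C)(C)C(C)(C)O1
Why: Miyaura borylation of the alkenyl bromide should give the 1,1-disubstituted alkenylboronate without touching the allylic silyl ether.

Step 3
Reactants: 3 tert-butyldimethyl{[2-(4,4,5,5-tetramethyl-1,3,2-dioxaborolan-2-yl)prop-2-en-1-yl]oxy}silane; 4 cyclopent-2-en-1-one
Product: 5 (3R)-3-[3-(tert-butyldimethylsilyloxy)prop-1-en-2-yl]cyclopentan-1-one
Conditions: [RhCl(C2H4)2]2 (2.5 mol%), (R)-BINAP (6 mol%), KOH (aq), dioxane/H2O, 50 °C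
Reagents that add atoms: none
Why: Rh/BINAP-catalysed asymmetric 1,4-addition of an alkenylboron reagent to a cyclic enone (Hayashi–Miyaura reaction) should set C5, the (R)-ligand directing the alkenyl group to the enone face that gives the (R)-ketone.

Step 4
Reactants: 5 (3R)-3-[3-(tert-butyldimethylsilyloxy)prop-1-en-2-yl]cyclopentan-1-one
Product: 6 (3R)-3-(3-hydroxyprop-1-en-2-yl)cyclopentan-1-one
Conditions: HF·pyridine, THF, 0 °C to rt
Reagents that add atoms: none
Why: Fluoride cleaves the silyl ether under conditions that leave the ketone and its β-stereocenter untouched.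

Step 5
Reactants: 6 (3R)-3-(3-hydroxyprop-1-en-2-yl)cyclopentan-1-one
Product: 7 methyl 2-[(1R)-3-oxocyclopentyl]prop-2-en-1-yl carbonate
Conditions: ClCO2Me, pyridine, CH2Cl2, 0 °C
Reagents that add atoms: methyl chloroformate COC(=O)Cl
Why: Acylation of the alcohol installs C1 as a carbonate tethered through O2 and C3, ready for delivery to C9.

Step 6
Reactants: 7 methyl 2-[(1R)-3-oxocyclopentyl]prop-2-en-1-yl carbonate
Product: 8 (4aR,7aR)-4-methylidenehexahydrocyclopenta[c]pyran-1,7-dione (cis-fused β-keto δ-lactone)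
Conditions: NaH (2.2 equiv), MeOH (cat.), THF, 0 to 50 °C; aq NH4Cl
Reagents that add atoms: none
Why: Intramolecular Claisen-type C-acylation (Dieckmann-like) under equilibrating conditions should work because only the C9 enolate can close the six-membered lactone, which must be cis-fused, and the doubly stabilised enolate of the product drives the equilibrium.

Step 7
Reactants: 8 (4aR,7aR)-4-methylidenehexahydrocyclopenta[c]pyran-1,7-dione
Product: 10 (4aR,7aR)-6-hydroxy-4-methylidenehexahydrocyclopenta[c]pyran-1,7-dione (both epimers at the carbinol carbon C7 of the iridoid skeleton), via dilithium dienolate 9 (not isolated)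
Conditions: LiN(iPr)2 (2.3 equiv), THF, −78 to −30 °C; then 2-(benzenesulfonyl)-3-phenyloxaziridine, −78 °C
Reagents that add atoms: 2-(benzenesulfonyl)-3-phenyloxaziridine O=S(=O)(c1ccccc1)N1OC1c1ccccc1
Why: The Weiler dianion of the β-keto lactone reacts with electrophiles at its γ-carbon C7, and the Davis oxaziridine transfers oxygen there; the configuration formed is of no consequence because C7 is oxidised next.

Step 8
Reactants: 10 (4aR,7aR)-6-hydroxy-4-methylidenehexahydrocyclopenta[c]pyran-1,7-dione
Product: 11 (4aS)-7-hydroxy-4-methylidene-3,4,4a,5-tetrahydrocyclopenta[c]pyran-1,6-dione (enol form of the 7,8-dione of the iridoid skeleton)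
Conditions: Dess–Martin periodinane, NaHCO3, CH2Cl2, 0 °C
Reagents that add atoms: none
Why: Dess–Martin oxidation of the acyloin gives the 1,2-dione, which should enolise toward C9 because that enol is conjugated with both the C7 ketone and the lactone carbonyl.

Step 9
Reactants: 11 (4aS)-7-hydroxy-4-methylidene-3,4,4a,5-tetrahydrocyclopenta[c]pyran-1,6-dione
Product: 12 (4aS)-7-[(4-methoxyphenyl)methoxy]-4-methylidene-3,4,4a,5-tetrahydrocyclopenta[c]pyran-1,6-dione
Conditions: 4-MeOC6H4CH2Cl, K2CO3, Bu4NI (cat.), DMF, rt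
Reagents that add atoms: 4-methoxybenzyl chloride COc1ccc(CCl)cc1
Why: Williamson O-alkylation of the acidic enol should prevail because C9 is already fully substituted, and it puts on O8 a group that cannot migrate to O7 and is removable by oxidation.

Step 10
Reactants: 12 (4aS)-7-[(4-methoxyphenyl)methoxy]-4-methylidene-3,4,4a,5-tetrahydrocyclopenta[c]pyran-1,6-dione
Product: 13 (4aR,7aR)-6-[dimethyl(phenyl)silyl]oxy-7-[(4-methoxyphenyl)methoxy]-4-methylidene-3,4,4a,5-tetrahydro-7aH-cyclopenta[c]pyran-1-one
Conditions: [(Ph3P)CuH]6 (5 mol%), PhMe2SiH (1.5 equiv), toluene, rt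
Reagents that add atoms: dimethylphenylsilane C[SiH](C)c1ccccc1
Why: Catalytic copper hydride 1,4-hydrosilylation of the enone should deliver hydride to C9 (β to the ketone, the stronger acceptor, whereas C8 carries the deactivating alkoxy group) from the convex face anti to the C5 substituent, which sets the cis ring fusion and gives the regiodefined C7 silyl enol ether.

Step 11
Reactants: 14 (2E)-4-methylpent-2-enal; 15 tert-butyl 3-oxobutanoate
Product: 17 (5S)-5-(propan-2-yl)cyclohex-2-en-1-one, via Michael adduct 16 (not isolated)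
Conditions: (R)-2-{bis[3,5-bis(trifluoromethyl)phenyl](trimethylsilyloxy)methyl}pyrrolidine (10 mol%), neat, rt; then TsOH·H2O, toluene, 80 °C
Reagents that add atoms: none
Why: Iminium-catalysed Michael addition of the β-keto ester, in which the diarylprolinol silyl ether shields one face of the iminium ion and so sets the isopropyl stereocenter, is followed by acid-mediated intramolecular aldol condensation, tert-butyl ester cleavage and decarboxylation to the cyclohexenone.

Step 12
Reactants: 17 (5S)-5-(propan-2-yl)cyclohex-2-en-1-one; 18 prop-1-en-2-ylmagnesium bromide; 19 3-bromoprop-1-ene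
Product: 21 (2R,3S,5S)-2-allyl-3-(prop-1-en-2-yl)-5-(propan-2-yl)cyclohexan-1-one, via bromomagnesium enolate 20 (not isolated)
Conditions: CuBr·SMe2 (5 mol%), THF, −40 °C; then allyl bromide, DMPU, −40 °C to rt
Reagents that add atoms: none
Why: Copper-catalysed conjugate addition of the Grignard reagent should occur trans to the 5-isopropyl group (setting guaiane C5), and the regiodefined enolate is then allylated at C1 trans to the new isopropenyl group.

Step 13
Reactants: 21 (2R,3S,5S)-2-allyl-3-(prop-1-en-2-yl)-5-(propan-2-yl)cyclohexan-1-one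
Product: 23 (3aS,6S,7aS)-1-methyl-6-(propan-2-yl)-3,3a,5,6,7,7a-hexahydro-4H-inden-4-one (cis-fused), via trans-fused ketone 22 (not isolated)
Conditions: second-generation Grubbs catalyst (H2IMes)(PCy3)Cl2Ru=CHPh (5 mol%), CH2Cl2, 40 °C; then DBU (0.3 equiv), rt
Reagents that add atoms: none
Why: Ring-closing metathesis of the allyl and isopropenyl groups closes the cyclopentene, and base equilibration at the α-carbon C1 should give the cis-fused ketone because only the cis fusion lets the isopropyl group sit equatorial.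

Step 14
Reactants: 23 (3aS,6S,7aS)-1-methyl-6-(propan-2-yl)-3,3a,5,6,7,7a-hexahydro-4H-inden-4-one
Product: 24 (1R,3aS,6S,7aR)-1-methyl-6-(propan-2-yl)octahydro-4H-inden-4-one
Conditions: H2 (1 atm), 10% Pd/C, EtOAc, rt
Reagents that add atoms: none
Why: Heterogeneous hydrogenation should add hydrogen to the convex face of the cis-fused bicycle, placing the methyl group on the concave face, cis to C6, and so setting guaiane C4.

Step 15
Reactants: 24 (1R,3aS,6S,7aR)-1-methyl-6-(propan-2-yl)octahydro-4H-inden-4-one
Product: 25 trimethyl{[(1R,3aS,6R,7aR)-1-methyl-6-(propan-2-yl)-2,3,3a,6,7,7a-hexahydro-1H-inden-4-yl]oxy}silane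
Conditions: LiN(iPr)2, Me3SiCl (in situ), THF, −78 °C
Reagents that add atoms: chlorotrimethylsilane C[Si](C)(C)Cl
Why: Kinetic deprotonation should occur at the less hindered methylene C8, not at the ring-fusion methine, giving the less substituted silyl enol ether.

Step 16
Reactants: 25 trimethyl{[(1R,3aS,6R,7aR)-1-methyl-6-(propan-2-yl)-2,3,3a,6,7,7a-hexahydro-1H-inden-4-yl]oxy}silane
Product: 26 siloxycyclopropane formed by adding CH2 across the enol ether double bond of 25 (tricyclic, Me3SiO on the ring-fusion cyclopropane carbon, either face)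
Conditions: Et2Zn, CH2I2, CH2Cl2, 0 °C to rt
Reagents that add atoms: diiodomethane ICI
Why: Simmons–Smith cyclopropanation (Furukawa variant) is fast on electron-rich silyl enol ethers, and the face of addition does not matter because both new centers are lost in the next step.

Step 17
Reactants: 26 siloxycyclopropane
Product: 28 (3R,3aR,5R,8aS)-3-methyl-5-(propan-2-yl)-2,3,3a,4,5,8a-hexahydroazulen-8(1H)-one, via β-chloro ketone 27 (not isolated)
Conditions: FeCl3 (2.2 equiv), DMF, 0 °C; then NaOAc, MeOH, 40 °C
Reagents that add atoms: none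
Why: Ito–Saegusa ring expansion, in which oxidation by FeCl3 cleaves the internal cyclopropane bond to the ring-enlarged β-chloro ketone and mild acetate-mediated elimination gives the cycloheptenone, inserts C9 as a single carbon and should leave the epimerisable C1 untouched.

Step 18
Reactants: 28 (3R,3aR,5R,8aS)-3-methyl-5-(propan-2-yl)-2,3,3a,4,5,8a-hexahydroazulen-8(1H)-one
Product: 29 (3R,3aR,8aS)-3-methyl-5-(propan-2-yl)-1,2,3,3a,4,8a-hexahydroazulen-8-yl trifluoromethanesulfonate
Conditions: Tf2O, 2,6-di-tert-butyl-4-methylpyridine, CH2Cl2, 0 °C to rt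
Reagents that add atoms: trifluoromethanesulfonic anhydride O=S(=O)(OS(=O)(=O)C(F)(F)F)C(F)(F)F
Why: O-Triflation of the enone and loss of the γ-proton at C7 from the resulting allyl cation should give the through-conjugated dienyl triflate, as with steroidal 4-en-3-ones, and this erases the controlling C7 stereocenter.

Step 19
Reactants: 29 (3R,3aR,8aS)-3-methyl-5-(propan-2-yl)-1,2,3,3a,4,8a-hexahydroazulen-8-yl trifluoromethanesulfonate
Product: 30 (3R,3aR,8aS)-3-methyl-5-(propan-2-yl)-1,2,3,3a,4,8a-hexahydroazulene-8-carboxylic acid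
Conditions: Pd(OAc)2 (5 mol%), Ph2P(CH2)3PPh2, CO (1 atm), Et3N, DMF/H2O, 60 °C
Reagents that add atoms: carbon monoxide [C-]#[O+]; water O
Why: Pd(OAc)2/diphosphine-catalysed hydroxycarbonylation of the alkenyl triflate (oxidative addition, CO insertion, hydrolysis of the acyl complex) installs C14 with retention of the diene.

Step 20
Reactants: 30 (3R,3aR,8aS)-3-methyl-5-(propan-2-yl)-1,2,3,3a,4,8a-hexahydroazulene-8-carboxylic acid
Product: 31 chloromethyl (3R,3aR,8aS)-3-methyl-5-(propan-2-yl)-1,2,3,3a,4,8a-hexahydroazulene-8-carboxylate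
Conditions: ClCH2OSO2Cl, NaHCO3, Bu4NHSO4 (cat.), CH2Cl2/H2O, rt
Reagents that add atoms: chloromethyl chlorosulfate ClCOS(=O)(=O)Cl
Why: Phase-transfer O-alkylation of the carboxylate by chloromethyl chlorosulfate, which reacts at carbon with loss of chlorosulfate, attaches the future C10 to the acid.

Step 21
Reactants: 31 chloromethyl (3R,3aR,8aS)-3-methyl-5-(propan-2-yl)-1,2,3,3a,4,8a-hexahydroazulene-8-carboxylate
Product: 32 iodomethyl (3R,3aR,8aS)-3-methyl-5-(propan-2-yl)-1,2,3,3a,4,8a-hexahydroazulene-8-carboxylate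
Conditions: NaI, acetone, rt, dark
Reagents that add atoms: sodium iodide [Na+].[I-]
Why: Finkelstein exchange, driven by precipitation of NaCl, gives the more reactive and softer iodide, which is used at once.

Step 22
Reactants: 13 (4aR,7aR)-6-[dimethyl(phenyl)silyl]oxy-7-[(4-methoxyphenyl)methoxy]-4-methylidene-3,4,4a,5-tetrahydro-7aH-cyclopenta[c]pyran-1-one; 32 iodomethyl (3R,3aR,8aS)-3-methyl-5-(propan-2-yl)-1,2,3,3a,4,8a-hexahydroazulene-8-carboxylate
Product: 34 [(4aR,7S,7aR)-7-[(4-methoxyphenyl)methoxy]-4-methylidene-1,6-dioxohexahydrocyclopenta[c]pyran-7-yl]methyl (3R,3aR,8aS)-3-methyl-5-(propan-2-yl)-1,2,3,3a,4,8a-hexahydroazulene-8-carboxylate, via sulfonium enolate 33 (not isolated)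
Conditions: [(Me2N)3S]+[Me3SiF2]− (TASF, 1.1 equiv), THF, −78 °C; then 32 (1.2 equiv), −78 to −20 °C
Reagents that add atoms: none
Why: Proposed new method: fluoride from TASF cleaves the O7–Si bond of 13 to give the regiodefined tris(dimethylamino)sulfonium enolate 33, whose only nucleophilic carbon is C8 because O8 is held as a PMB ether that cannot migrate, and this enolate displaces iodide in an SN2 step from the primary carbon of 32 that is activated by the adjacent oxygen, which forms the C8–C10 bond and joins the two halves. The closest known reaction type is the fluoride-triggered C-alkylation of silyl enol ethers with reactive halides (allyl, benzyl and alkoxymethyl halides), extended here to an acyloxymethyl iodide. No ring is closed. The one new stereocenter, C8, is controlled by the cis-fused bicyclic lactone: the electrophile should approach the enolate on the convex face, anti to the C9–C1 bond, so that C10 ends trans to C1 and O8 stays on the concave face as in the target. The step needs C- over O-alkylation and displacement at CH2–I over attack at the ester carbonyl or conjugate addition to the dienoate: the soft iodide leaving group, the low temperature and the α-branched, conjugated carbonyl of 32 should secure this, and the product cannot eliminate the carboxylate because C8 has become quaternary.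

Step 23
Reactants: 34 [(4aR,7S,7aR)-7-[(4-methoxyphenyl)methoxy]-4-methylidene-1,6-dioxohexahydrocyclopenta[c]pyran-7-yl]methyl (3R,3aR,8aS)-3-methyl-5-(propan-2-yl)-1,2,3,3a,4,8a-hexahydroazulene-8-carboxylate
Product: 35 [(4aR,6S,7S,7aR)-6-hydroxy-7-[(4-methoxyphenyl)methoxy]-4-methylidene-1-oxohexahydrocyclopenta[c]pyran-7-yl]methyl (3R,3aR,8aS)-3-methyl-5-(propan-2-yl)-1,2,3,3a,4,8a-hexahydroazulene-8-carboxylate
Conditions: NaBH4, MeOH/THF, −40 °C; AcOH quench
Reagents that add atoms: none
Why: Borohydride reduction of the C7 ketone should take place on the convex face, anti to the C8–O bond (polar Felkin–Anh control) and away from the lactone ring, giving the C7 hydroxyl cis to O8, while the low temperature spares lactone, ester and dienoate.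

Step 24
Reactants: 35 [(4aR,6S,7S,7aR)-6-hydroxy-7-[(4-methoxyphenyl)methoxy]-4-methylidene-1-oxohexahydrocyclopenta[c]pyran-7-yl]methyl (3R,3aR,8aS)-3-methyl-5-(propan-2-yl)-1,2,3,3a,4,8a-hexahydroazulene-8-carboxylate
Product: 36 nardostachysin, [(4aR,6S,7S,7aR)-6,7-dihydroxy-4-methylidene-1-oxohexahydrocyclopenta[c]pyran-7-yl]methyl (3R,3aR,8aS)-3-methyl-5-(propan-2-yl)-1,2,3,3a,4,8a-hexahydroazulene-8-carboxylate
Conditions: DDQ, CH2Cl2/pH 7 phosphate buffer, 0 °C to rt
Reagents that add atoms: none
Why: Oxidative cleavage of the electron-rich PMB ether by DDQ frees the tertiary C8 hydroxyl under neutral conditions that the electron-poor dienoate, the lactone and the exocyclic alkene should tolerate; any p-methoxybenzylidene acetal formed with the C7 hydroxyl is hydrolysed with aqueous acetic acid.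

**Compound list**

1 | 2-bromoprop-2-en-1-ol | C=C(Br)CO | starting material
2 | tert-butyl[(2-bromoprop-2-en-1-yl)oxy]dimethylsilane | C=C(Br)CO[Si](C)(C)C(C)(C)C | intermediate
3 | tert-butyldimethyl{[2-(4,4,5,5-tetramethyl-1,3,2-dioxaborolan-2-yl)prop-2-en-1-yl]oxy}silane | C=C(CO[Si](C)(C)C(C)(C)C)B1OC(C)(C)C(C)(C)O1 | intermediate
4 | cyclopent-2-en-1-one | O=C1C=CCC1 | starting material
5 | (3R)-3-[3-(tert-butyldimethylsilyloxy)prop-1-en-2-yl]cyclopentan-1-one | O=C1C[C@H](C(=C)CO[Si](C)(C)C(C)(C)C)CC1 | intermediate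
6 | (3R)-3-(3-hydroxyprop-1-en-2-yl)cyclopentan-1-one | O=C1C[C@H](C(=C)CO)CC1 | intermediate
7 | methyl 2-[(1R)-3-oxocyclopentyl]prop-2-en-1-yl carbonate | O=C1C[C@H](C(=C)COC(=O)OC)CC1 | intermediate
8 | (4aR,7aR)-4-methylidenehexahydrocyclopenta[c]pyran-1,7-dione (cis-fused) | C=C1COC(=O)[C@@H]2[C@H]1CCC2=O | intermediate
9 | dilithium dienolate of 8 (C9 and C7 deprotonated) | C=C1COC([O-])=C2C([O-])=CC[C@@H]12.[Li+].[Li+] | intermediate
10 | (4aR,7aR)-6-hydroxy-4-methylidenehexahydrocyclopenta[c]pyran-1,7-dione (both carbinol epimers) | C=C1COC(=O)[C@@H]2[C@H]1CC(O)C2=O | intermediate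
11 | (4aS)-7-hydroxy-4-methylidene-3,4,4a,5-tetrahydrocyclopenta[c]pyran-1,6-dione | C=C1COC(=O)C2=C(O)C(=O)C[C@@H]12 | intermediate
12 | (4aS)-7-[(4-methoxyphenyl)methoxy]-4-methylidene-3,4,4a,5-tetrahydrocyclopenta[c]pyran-1,6-dione | C=C1COC(=O)C2=C(OCc3ccc(OC)cc3)C(=O)C[C@@H]12 | intermediate
13 | (4aR,7aR)-6-[dimethyl(phenyl)silyl]oxy-7-[(4-methoxyphenyl)methoxy]-4-methylidene-3,4,4a,5-tetrahydro-7aH-cyclopenta[c]pyran-1-one | C=C1COC(=O)[C@@H]2[C@H]1CC(O[Si](C)(C)c3ccccc3)=C2OCc4ccc(OC)cc4 | intermediate
14 | (2E)-4-methylpent-2-enal | CC(C)/C=C/C=O | starting material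
15 | tert-butyl 3-oxobutanoate | CC(=O)CC(=O)OC(C)(C)C | starting material
16 | tert-butyl (3R)-2-acetyl-4-methyl-3-(2-oxoethyl)pentanoate (C2 epimers) | O=CC[C@H](C(C)C)C(C(C)=O)C(=O)OC(C)(C)C | intermediate
17 | (5S)-5-(propan-2-yl)cyclohex-2-en-1-one | O=C1C[C@@H](C(C)C)CC=C1 | intermediate
18 | prop-1-en-2-ylmagnesium bromide | C=C(C)[Mg]Br | starting material
19 | 3-bromoprop-1-ene (allyl bromide) | C=CCBr | starting material
20 | bromomagnesium enolate of (3S,5S)-3-(prop-1-en-2-yl)-5-(propan-2-yl)cyclohexan-1-one (isopropenyl trans to isopropyl) | Br[Mg]OC1=C[C@@H](C(C)=C)C[C@H](C(C)C)C1 | intermediate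
21 | (2R,3S,5S)-2-allyl-3-(prop-1-en-2-yl)-5-(propan-2-yl)cyclohexan-1-one | O=C1C[C@@H](C(C)C)C[C@H](C(C)=C)[C@H]1CC=C | intermediate
22 | (3aR,6S,7aS)-1-methyl-6-(propan-2-yl)-3,3a,5,6,7,7a-hexahydro-4H-inden-4-one (trans-fused) | O=C1C[C@@H](C(C)C)C[C@@H]2C(C)=CC[C@@H]12 | intermediate
23 | (3aS,6S,7aS)-1-methyl-6-(propan-2-yl)-3,3a,5,6,7,7a-hexahydro-4H-inden-4-one (cis-fused) | O=C1C[C@@H](C(C)C)C[C@@H]2C(C)=CC[C@H]12 | intermediate
24 | (1R,3aS,6S,7aR)-1-methyl-6-(propan-2-yl)octahydro-4H-inden-4-one | O=C1C[C@@H](C(C)C)C[C@@H]2[C@H](C)CC[C@H]12 | intermediate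
25 | trimethyl{[(1R,3aS,6R,7aR)-1-methyl-6-(propan-2-yl)-2,3,3a,6,7,7a-hexahydro-1H-inden-4-yl]oxy}silane | C[Si](C)(C)OC1=C[C@@H](C(C)C)C[C@@H]2[C@H](C)CC[C@H]12 | intermediate
26 | siloxycyclopropane from 25 (CH2 added across the enol ether double bond) | C[Si](C)(C)OC13CC3[C@@H](C(C)C)C[C@@H]2[C@H](C)CC[C@H]12 | intermediate
27 | (3R,3aR,8aS)-6-chloro-3-methyl-5-(propan-2-yl)octahydroazulen-8(1H)-one (isopropyl carbon as in 28, both C6 epimers) | O=C1CC(Cl)[C@@H](C(C)C)C[C@@H]2[C@H](C)CC[C@H]12 | intermediate
28 | (3R,3aR,5R,8aS)-3-methyl-5-(propan-2-yl)-2,3,3a,4,5,8a-hexahydroazulen-8(1H)-one | O=C1C=C[C@@H](C(C)C)C[C@@H]2[C@H](C)CC[C@H]12 | intermediate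
29 | (3R,3aR,8aS)-3-methyl-5-(propan-2-yl)-1,2,3,3a,4,8a-hexahydroazulen-8-yl trifluoromethanesulfonate | O=S(=O)(OC1=CC=C(C(C)C)C[C@@H]2[C@H](C)CC[C@H]12)C(F)(F)F | intermediate
30 | (3R,3aR,8aS)-3-methyl-5-(propan-2-yl)-1,2,3,3a,4,8a-hexahydroazulene-8-carboxylic acid | OC(=O)C1=CC=C(C(C)C)C[C@@H]2[C@H](C)CC[C@H]12 | intermediate
31 | chloromethyl (3R,3aR,8aS)-3-methyl-5-(propan-2-yl)-1,2,3,3a,4,8a-hexahydroazulene-8-carboxylate | ClCOC(=O)C1=CC=C(C(C)C)C[C@@H]2[C@H](C)CC[C@H]12 | intermediate
32 | iodomethyl (3R,3aR,8aS)-3-methyl-5-(propan-2-yl)-1,2,3,3a,4,8a-hexahydroazulene-8-carboxylate | ICOC(=O)C1=CC=C(C(C)C)C[C@@H]2[C@H](C)CC[C@H]12 | intermediate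
33 | tris(dimethylamino)sulfonium enolate of the C7 ketone (O8 PMB ether, cis-fused lactone) | C=C1COC(=O)[C@@H]2[C@H]1CC([O-])=C2OCc3ccc(OC)cc3.CN(C)[S+](N(C)C)N(C)C | intermediate
34 | [(4aR,7S,7aR)-7-[(4-methoxyphenyl)methoxy]-4-methylidene-1,6-dioxohexahydrocyclopenta[c]pyran-7-yl]methyl (3R,3aR,8aS)-3-methyl-5-(propan-2-yl)-1,2,3,3a,4,8a-hexahydroazulene-8-carboxylate | C=C1COC(=O)[C@@H]2[C@H]1CC(=O)[C@@]2(OCc3ccc(OC)cc3)COC(=O)C3=CC=C(C(C)C)C[C@@H]4[C@H](C)CC[C@H]34 | intermediate
35 | [(4aR,6S,7S,7aR)-6-hydroxy-7-[(4-methoxyphenyl)methoxy]-4-methylidene-1-oxohexahydrocyclopenta[c]pyran-7-yl]methyl (3R,3aR,8aS)-3-methyl-5-(propan-2-yl)-1,2,3,3a,4,8a-hexahydroazulene-8-carboxylate | C=C1COC(=O)[C@@H]2[C@H]1C[C@H](O)[C@@]2(OCc3ccc(OC)cc3)COC(=O)C3=CC=C(C(C)C)C[C@@H]4[C@H](C)CC[C@H]34 | intermediate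
36 | nardostachysin | C=C1COC(=O)[C@@H]2[C@H]1C[C@H](O)[C@@]2(O)COC(=O)C3=CC=C(C(C)C)C[C@@H]4[C@H](C)CC[C@H]34 | target

**Count and risks**

Total step count: 24. Longest linear sequence: 14 steps (steps 11 to 21, then 22 to 24).

Step 22 (Proposed new method). What may go wrong: alkylation of the naked enolate on oxygen instead of carbon, transfer of the acyl group of 32 to the enolate, or fluoride attack on 32. The fallback uses known chemistry and runs from silyl enol ether 13 back to ketone 34. Fluoride-catalysed aldol addition of 13 to monomeric formaldehyde (Bu4NF cat., THF, −78 °C) should give, again by convex-face attack at C8, the hydroxymethyl ketone F1. Its primary hydroxyl is then esterified with acid 30 (carbodiimide, DMAP; Steglich esterification) to give 34. In this variant the C8–C10 bond is made with a one-carbon unit and the halves are joined at the ester oxygen.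

Step 10. What may go wrong: hydride delivery to C8 (conjugate to the lactone carbonyl) followed by loss of the PMB-oxy group, or 1,2-reduction of the C7 ketone. The fallback runs from enone 12 to ketone 34. Carbonyl-directed 1,4-hydrosilylation with RhCl(PPh3)3 and Et3SiH (benzene, 50 °C) binds silicon to the ketone oxygen before hydrogen passes to C9, so the hydride cannot reach C8. It should give the triethylsilyl enol ether F2, which is taken through the conditions of step 22 in place of 13.

Step 23. What may go wrong: poor facial selectivity of hydride delivery at C7, because the C10 substituent on the convex face competes with the O8 ether on the concave face; acyl migration from O10 to the new alkoxide is a second hazard. The fallback runs from ketone 34 to alcohol 35 and replaces substrate control by reagent control. Corey–Bakshi–Shibata reduction with (R)-2-methyl-CBS-oxazaborolidine and catecholborane at −78 °C distinguishes the small C6 methylene from the fully substituted C8 and should give the (S)-configured C7 carbinol without a basic alkoxide. This fallback makes no new compound (F0).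

**Further compounds**

F1 | step 22 | (4aR,7S,7aR)-7-(hydroxymethyl)-7-[(4-methoxyphenyl)methoxy]-4-methylidenehexahydrocyclopenta[c]pyran-1,6-dione | C=C1COC(=O)[C@@H]2[C@H]1CC(=O)[C@@]2(OCc3ccc(OC)cc3)CO
F2 | step 10 | (4aR,7aR)-7-[(4-methoxyphenyl)methoxy]-4-methylidene-6-(triethylsilyloxy)-3,4,4a,5-tetrahydro-7aH-cyclopenta[c]pyran-1-one | C=C1COC(=O)[C@@H]2[C@H]1CC(O[Si](CC)(CC)CC)=C2OCc3ccc(OC)cc3
F0 | step 23 | none | none
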